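(Readings and results come from a simulation on assumed constants, noise included.)

You cannot read the share of D in D plus J at 10 h off either run, since that time is earlier than the first reading, at 1.04 d.

| flask | E | Q | remark | time |
|---|---|---|---|---|
| Monday's | 7.5 mM | 1.5 mM | run made earlier |  |
| Wednesday's | 30 mM | 1.5 mM | run made earlier |  |
| flask | 15 mM | 1.5 mM |  | 15 d |

| run | time / d | D / % | J / % |
|---|---|---|---|
| Monday's | 3.00 | 3 | 41 |
| Monday's | 6.00 | 2 | 69 |
| Monday's | 10.0 | 1 | 68 |
| Monday's | 12.0 | 5 | 70 |
| Wednesday's | 1.04 | 0 | 2 |
| Wednesday's | 2.00 | 1 | 10 |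
| Wednesday's | 5.00 | 1 | 13 |
| Wednesday's | 12.0 | 0 | 28 |

(scatter of a reading: 2 percentage points)

1. share of D in D plus J at 10 h
2. share of D in D plus J at 15 d

- E is a solid; its amount is given per volume of the solution
- the numbers in the tables scatter with a standard deviation of 2 percentage points
- at the start none of E is in solution

The runs do give a pace and an end. Wednesday's J reads 28% of its charge at 12.0 d, a pace of 0.700 mM d⁻¹. Monday's J lies flat from 6.00 d at about 69.0% of the charge, and over those readings D makes up 3.72% of D plus J.

For this flask at 15 d, taking that pace to hold, the fill number comes to 1.01. The fill number is the J that the pace makes by a given time, divided by the J that the charge ends with.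

| Flask and time | Fill number |
|---|---|
| Monday's, 12.0 d | 1.62 |
| This flask, 15 d | 1.01 |
| This flask, 10 h | 0.0282 |

A fill number near 1 means that the pace has just made the end J, so my reckoning carries Monday's share, 3.72%, to 15 d. One number is not enough at 10 h: by that pace hardly any of the end J has formed, the number does not say how D and J divide, and I give no figure there.

The forecast gives 4% at 10 h and 4% at 15 d, on the ground that “D shows no trend with time or loading”.

The flask gives 28.5% at 10 h and 3.97% at 15 d.

    L ⇌ J (K = 2.50, k = 1.20 × 10⁻⁵ s⁻¹)
    L + Q ⇌ D + Q, rate k2*[L]*[Q] forward; the back reaction follows from the equilibrium constant (K = 0.0970, k = 0.0180 L mol⁻¹ s⁻¹)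
    E ⇌ L, rate k3*(cs3 - [L]) while solid is left; crystals form when [L] > cs3 (solubility = 4.90 mM, k = 5.90 × 10⁻⁶ s⁻¹)

Left far beyond 15 d, this flask's share stands at 3.74%, the end under thermodynamic control. The fill number times 69.0% gives J of 69.7% at 15 d, and this flask holds 65.5%. With the pace held, the fill number stays 1.01 for a neighbour flask with 0.38 mM of Q, which ends with 65.5% of J and a D share of 3.96%.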